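**Retrosynthetic overview**
1. The nitrogen ring is formed last. The C1–C8a and C1–N bonds come from Pictet–Spengler closure of an open-chain N-methyl biaryl amine with acetaldehyde, and the 3R centre induces 1R (1,3-trans).
2. The biaryl bond C5–C8' is made just before that, by joining two innately nucleophilic aryl C–H carbons. PhI(OCOCF3)2 inverts the polarity of the naphthalene (radical cation = aryl-cation synthon), and the chiral aminophenol captures it para to OH. The new aryl group also blocks that site, so the later ring closure can only go ortho to OH, which gives the 8-OH/6-OMe pattern.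
3. The aminophenol comes from the 3,5-dimethoxyphenyl Grignard reagent and the D-alaninol-derived cyclic sulfamidate (source of 3R). Boc is then reduced to NMe, and one of the two equivalent OMe groups is cleaved.
4. The naphthalene comes from directed ortho-metalation/methallylation of a benzamide, followed by anionic annulation to build the second carbocycle.
5. Ring order: naphthalene ring, then the biaryl bond, then the tetrahydroisoquinoline ring.

**Assumption:** the SMILES fixes only C1 and C3 (both R, 1,3-trans). The rotationally hindered C5–C8' axis is not encoded and is not controlled here. Steps 6 and 7 give both atropo-diastereomers, both match the given SMILES, and they are separated by HPLC at the end.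

**Step 1**
Reactants: 1 N,N-diethyl-2-methoxybenzamide; 2 3-bromo-2-methylprop-1-ene
Product: 5 N,N-diethyl-2-methoxy-6-(2-methylprop-2-en-1-yl)benzamide, via aryllithium 3 (not isolated), via arylmagnesium bromide 4 (not isolated)
Conditions: s-BuLi, TMEDA, THF, −78 °C; MgBr2·OEt2, −78 to 0 °C; then 2, 0 °C to rt
Reagents that add atoms: none
Why: Directed ortho-metalation: the tertiary amide is a stronger directing group than OMe, so lithiation occurs at C6, and transmetalation to magnesium gives a less basic aryl nucleophile that the allylic bromide allylates cleanly.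

**Step 2**
Reactants: 5 N,N-diethyl-2-methoxy-6-(2-methylprop-2-en-1-yl)benzamide
Product: 7 1,8-dimethoxy-3-methylnaphthalene, via lithium naphtholate 6 (not isolated)
Conditions: LiN(iPr)2, THF, −78 °C to rt; then Me2SO4, DMPU, rt to 40 °C
Reagents that add atoms: dimethyl sulfate, COS(=O)(=O)OC
Why: Anionic annulation of an ortho-allyl benzamide: the benzylic/allylic proton is removed, the terminal carbon of the allyl anion acylates on the amide, loss of diethylamide and tautomerisation give the naphtholate, and this is O-methylated in the same pot (Williamson-type alkylation).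

**Step 3**
Reactants: 8 1-bromo-3,5-dimethoxybenzene; 9 tert-butyl (4R)-4-methyl-1,2,3-oxathiazolidine-3-carboxylate 2,2-dioxide
Product: 12 tert-butyl N-[(2R)-1-(3,5-dimethoxyphenyl)propan-2-yl]carbamate, via Grignard reagent 10 (not isolated), via N-sulfamate salt 11 (not isolated)
Conditions: Mg, THF, reflux; CuI (10 mol %), 9, THF, −20 °C to rt; then 1 M aq. citric acid, rt
Reagents that add atoms: none
Why: Copper-catalysed SN2 opening of the cyclic sulfamidate at its primary C–O carbon leaves the D-alaninol-derived stereocentre untouched, so its R configuration becomes C3 of the target, and mild acid hydrolyses the N-sulfate without removing Boc.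

**Step 4**
Reactants: 12 tert-butyl N-[(2R)-1-(3,5-dimethoxyphenyl)propan-2-yl]carbamate
Product: 13 (2R)-1-(3,5-dimethoxyphenyl)-N-methylpropan-2-amine
Conditions: LiAlH4, THF, reflux; Fieser work-up
Reagents that add atoms: none
Why: Hydride reduction of the carbamate (loss of tert-butoxide, then reduction of the formamide stage) turns the protecting group into the N-methyl group the target needs, and the stereocentre is not involved.

**Step 5**
Reactants: 13 (2R)-1-(3,5-dimethoxyphenyl)-N-methylpropan-2-amine
Product: 15 3-methoxy-5-[(2R)-2-(methylamino)propyl]phenol, via sodium phenolate 14 (not isolated)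
Conditions: NaSEt, NMP, 130 °C; then H2O, pH 9
Reagents that add atoms: none
Why: Thiolate SN2 cleavage of an aryl methyl ether: the two OMe groups are equivalent, so only one monophenol can form, and the resulting phenolate deactivates the ring toward a second cleavage.

**Step 6 (key step)**
Reactants: 7 1,8-dimethoxy-3-methylnaphthalene; 15 3-methoxy-5-[(2R)-2-(methylamino)propyl]phenol
Product: 18 4-(4,5-dimethoxy-7-methylnaphthalen-1-yl)-3-methoxy-5-[(2R)-2-(methylamino)propyl]phenol, via ammonium trifluoroacetate 16 (not isolated), via naphthalene radical cation 17 (not isolated)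
Conditions: 15 (1.5 equiv), CF3CO2H, (CF3)2CHOH/CH2Cl2 1:1, −20 °C; slow co-addition of 7 and PhI(OCOCF3)2 (1.05 equiv); basic work-up
Reagents that add atoms: none
Why: Proposed new method: both carbons to be joined are innately nucleophilic C–H positions para to oxygen, so the polarity of the naphthalene is inverted: in the fluoroalcohol the trivalent iodine oxidant takes one electron from 7, the most easily oxidised component, to give radical cation 17, an aryl-cation (vinylogous enolonium) synthon with its charge para to OMe; 17 is attacked at its unhindered C5 (C4 is flanked by the methyl group) by the resorcinol-type ring of 16 para to OH (the solvated OH shields the ortho sites, and the meta-dioxygenation and ammonium group make 16 hard to oxidise and keep nitrogen inert), and a second one-electron oxidation with loss of two protons gives the biaryl; the closest known reaction type is the trivalent-iodine-mediated (Kita-type) oxidative arene–arene and phenol–arene cross-coupling in fluoroalcohols; no carbon stereocentre is formed and the axis is not controlled.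

**Step 7**
Reactants: 18 4-(4,5-dimethoxy-7-methylnaphthalen-1-yl)-3-methoxy-5-[(2R)-2-(methylamino)propyl]phenol; 19 acetaldehyde
Product: 21 ancistrocongoline B [(1R,3R)-5-(4,5-dimethoxy-7-methylnaphthalen-1-yl)-6-methoxy-1,2,3-trimethyl-1,2,3,4-tetrahydroisoquinolin-8-ol], via iminium ion 20 (not isolated)
Conditions: MeCHO (3 equiv), CF3CO2H, CH2Cl2, 4 Å MS, 0 °C to rt; basic work-up; HPLC
Reagents that add atoms: none
Why: Pictet–Spengler cyclisation: the only free carbon ortho to the side chain (ortho to OH, para to OMe) attacks the N-methyl iminium ion, and in the half-chair transition state the C3-methyl stays pseudo-equatorial while the new C1-methyl goes pseudo-axial to avoid the N-methyl and the peri 8-OH, so 3R induces 1R (1,3-trans), as is typical of N-alkylated 1-arylpropan-2-amines.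

**Compound list**
1 | N,N-diethyl-2-methoxybenzamide | CCN(CC)C(=O)c1ccccc1OC | starting material
2 | 3-bromo-2-methylprop-1-ene | C=C(C)CBr | starting material
3 | [2-(diethylcarbamoyl)-3-methoxyphenyl]lithium | CCN(CC)C(=O)c1c([Li])cccc1OC | intermediate
4 | [2-(diethylcarbamoyl)-3-methoxyphenyl]magnesium bromide | CCN(CC)C(=O)c1c([Mg]Br)cccc1OC | intermediate
5 | N,N-diethyl-2-methoxy-6-(2-methylprop-2-en-1-yl)benzamide | CCN(CC)C(=O)c1c(CC(C)=C)cccc1OC | intermediate
6 | lithium 8-methoxy-3-methylnaphthalen-1-olate | [Li+].[O-]c1cc(C)cc2cccc(OC)c12 | intermediate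
7 | 1,8-dimethoxy-3-methylnaphthalene | COc1cc(C)cc2cccc(OC)c12 | intermediate
8 | 1-bromo-3,5-dimethoxybenzene | COc1cc(Br)cc(OC)c1 | starting material
9 | tert-butyl (4R)-4-methyl-1,2,3-oxathiazolidine-3-carboxylate 2,2-dioxide | C[C@@H]1COS(=O)(=O)N1C(=O)OC(C)(C)C | starting material
10 | (3,5-dimethoxyphenyl)magnesium bromide | COc1cc([Mg]Br)cc(OC)c1 | intermediate
11 | bromomagnesium N-(tert-butoxycarbonyl)-N-[(2R)-1-(3,5-dimethoxyphenyl)propan-2-yl]sulfamate | C[C@@H](N(C(=O)OC(C)(C)C)S(=O)(=O)[O-])Cc1cc(OC)cc(OC)c1.[Mg+]Br | intermediate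
12 | tert-butyl N-[(2R)-1-(3,5-dimethoxyphenyl)propan-2-yl]carbamate | C[C@@H](NC(=O)OC(C)(C)C)Cc1cc(OC)cc(OC)c1 | intermediate
13 | (2R)-1-(3,5-dimethoxyphenyl)-N-methylpropan-2-amine | C[C@@H](NC)Cc1cc(OC)cc(OC)c1 | intermediate
14 | sodium 3-methoxy-5-[(2R)-2-(methylamino)propyl]phenolate | C[C@@H](NC)Cc1cc([O-])cc(OC)c1.[Na+] | intermediate
15 | 3-methoxy-5-[(2R)-2-(methylamino)propyl]phenol | C[C@@H](NC)Cc1cc(O)cc(OC)c1 | intermediate
16 | (2R)-1-(3-hydroxy-5-methoxyphenyl)-N-methylpropan-2-aminium trifluoroacetate | C[C@@H]([NH2+]C)Cc1cc(O)cc(OC)c1.[O-]C(=O)C(F)(F)F | intermediate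
17 | radical cation of 1,8-dimethoxy-3-methylnaphthalene, trifluoroacetate (one resonance form drawn) | C[O+]=C1C=C[CH]c2cc(C)cc(OC)c21.[O-]C(=O)C(F)(F)F | intermediate
18 | 4-(4,5-dimethoxy-7-methylnaphthalen-1-yl)-3-methoxy-5-[(2R)-2-(methylamino)propyl]phenol | C[C@@H](NC)Cc1cc(O)cc(OC)c1-c1ccc(OC)c2c(OC)cc(C)cc12 | intermediate
19 | acetaldehyde | CC=O | starting material
20 | N-ethylidene-N-methyl iminium trifluoroacetate of 18 | CC=[N+](C)[C@H](C)Cc1cc(O)cc(OC)c1-c1ccc(OC)c2c(OC)cc(C)cc12.[O-]C(=O)C(F)(F)F | intermediate
21 | ancistrocongoline B, (1R,3R)-5-(4,5-dimethoxy-7-methylnaphthalen-1-yl)-6-methoxy-1,2,3-trimethyl-1,2,3,4-tetrahydroisoquinolin-8-ol | COc1cc(O)c2c(c1-c1ccc(OC)c3c(OC)cc(C)cc13)C[C@@H](C)N(C)[C@@H]2C | target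

**Total step count:** 7. **Longest linear sequence:** 5 steps (8 → 12 → 13 → 15 → 18 → 21).

**Three steps most likely to fail**

**Step 6.**
- Risks: homocoupling of 7; attack by the phenol through the carbon ortho to OH or the carbon between the two oxygens; over-oxidation of 18.
- Fallback: sets out from 7 and 15 and comes back at 21. It gives up the dehydrogenative union and makes the axis by Suzuki–Miyaura coupling after ring closure.
- Boronate partner: C–H thianthrenation of 7 is para-selective and very sensitive to steric bulk. With thianthrene S-oxide and (CF3CO)2O in MeCN at 0 °C, followed by an NaBF4 wash, it gives the naphthyl thianthrenium tetrafluoroborate F1. Borylation (B2pin2, PdCl2(dppf), KOAc, dioxane, 80 °C) then gives the naphthyl pinacol boronate F2.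
- Iodide partner: NIS in MeCN at 0 °C iodinates 15, as its trifluoroacetate salt, para to OH to give the iodophenol F3. The iodine takes over the blocking role. Pictet–Spengler closure with 19, as in step 7, gives the trans 5-iodotetrahydroisoquinoline F4, whose tertiary amine can no longer N-arylate.
- Coupling: F2 and F4 (Pd(OAc)2, SPhos, K3PO4, toluene/H2O, 90 °C) give 21.

**Step 7.**
- Risks: an insufficient trans/cis ratio; slow closure next to the bulky biaryl; acetaldehyde alkylating the electron-rich naphthalene.
- Fallback: sets out from 18 and comes back at 21. It brings in the C1-methyl as a nucleophile rather than as part of the electrophile.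
- Sequence: formaldehyde with CF3CO2H in CH2Cl2 closes the ring to the 1-unsubstituted tetrahydroisoquinoline F5. mCPBA at −20 °C gives the N-oxide F6. One equivalent of (CF3CO)2O at −78 °C (Polonovski–Potier elimination toward the benzylic C1) gives the 3,4-dihydroisoquinolinium trifluoroacetate F7. Excess MeMgBr then adds anti to the pseudo-axial C3-methyl and delivers the 1,3-trans product 21.

**Step 3.**
- Risks: the Grignard reagent attacks the Boc carbonyl or sulfur instead of carbon; low conversion.
- Fallback: sets out from 10 and comes back at 13. It sets the C–N stereocentre by inversion instead of carrying it in from the building block.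
- Sequence: 10 opens (S)-propylene oxide (CuI, THF, −20 °C) to give the (S)-alcohol F8. MsCl and Et3N give the (S)-mesylate F9. Excess MeNH2 in THF/EtOH in a sealed tube at 65 °C displaces the mesylate by SN2 with inversion, giving (R)-13 directly, so 12 and step 4 are no longer needed.

**Further compounds**
F1 | step 6 | 5-(4,5-dimethoxy-7-methylnaphthalen-1-yl)-5H-thianthren-5-ium tetrafluoroborate | COc1cc(C)cc2c([S+]3c4ccccc4Sc4ccccc43)ccc(OC)c12.F[B-](F)(F)F
F2 | step 6 | 2-(4,5-dimethoxy-7-methylnaphthalen-1-yl)-4,4,5,5-tetramethyl-1,3,2-dioxaborolane | COc1cc(C)cc2c(B3OC(C)(C)C(C)(C)O3)ccc(OC)c12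
F3 | step 6 | 4-iodo-3-methoxy-5-[(2R)-2-(methylamino)propyl]phenol | C[C@@H](NC)Cc1cc(O)cc(OC)c1I
F4 | step 6 | (1R,3R)-5-iodo-6-methoxy-1,2,3-trimethyl-1,2,3,4-tetrahydroisoquinolin-8-ol | COc1cc(O)c2c(c1I)C[C@@H](C)N(C)[C@@H]2C
F5 | step 7 | (3R)-5-(4,5-dimethoxy-7-methylnaphthalen-1-yl)-6-methoxy-2,3-dimethyl-1,2,3,4-tetrahydroisoquinolin-8-ol | COc1cc(O)c2c(c1-c1ccc(OC)c3c(OC)cc(C)cc13)C[C@@H](C)N(C)C2
F6 | step 7 | N-oxide of F5 | COc1cc(O)c2c(c1-c1ccc(OC)c3c(OC)cc(C)cc13)C[C@@H](C)[N+](C)([O-])C2
F7 | step 7 | (3R)-5-(4,5-dimethoxy-7-methylnaphthalen-1-yl)-8-hydroxy-6-methoxy-2,3-dimethyl-3,4-dihydroisoquinolin-2-ium trifluoroacetate | COc1cc(O)c2c(c1-c1ccc(OC)c3c(OC)cc(C)cc13)C[C@@H](C)[N+](C)=C2.[O-]C(=O)C(F)(F)F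
F8 | step 3 | (2S)-1-(3,5-dimethoxyphenyl)propan-2-ol | C[C@H](O)Cc1cc(OC)cc(OC)c1
F9 | step 3 | (2S)-1-(3,5-dimethoxyphenyl)propan-2-yl methanesulfonate | C[C@H](OS(C)(=O)=O)Cc1cc(OC)cc(OC)c1
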